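Numbering: cyclooctane C1 (CHOAc), C2 (CH2), C3 (CHMe), C4/C5 (cyclopropane CH), C6/C7 (butenolide β/α carbons), C8 (CH bearing the side chain), C1′ (side-chain CHMe).
Retrosynthesis: removing the acetate, the C6=C7 unsaturation and the cyclopropane CH2 leaves a 4-cyclooctenone. Its O=C1–C2–C3–C4=C5 segment (carbinol carbon, CH2, CHMe, cyclopropane as a masked Z-alkene) is a γ,δ-unsaturated ketone, so a Claisen retron lies inside the eight-membered ring.
Cutting C2–C3 and rejoining C5–O–C1 contracts that ring to a 2-methylene-6-[(E)-propenyl]tetrahydropyran trans-fused to the γ-lactone. Further cuts are O–C1 (selenoetherification), C4–C5 (alkenyl addition to an aldehyde) and C7–C8 (Michael addition of (R)-citronellal).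
Forward order: chain C1–C8–C7–C6, then γ-lactone, tetrahydropyran template, cyclooctene (the [3,3] shift opens the pyran), cyclopropane, butenolide, acetate.
Stereochemistry: C1′ is bought. C8 and the relay centre C7 come from an amine catalyst. C6 (thermodynamic lactone) and the C5 carbinol (Felkin–Anh) are relayed, and the pyran passes C5 on to C3. C1, C4 and C5 follow by substrate control, and the relay centres are erased on the way.

Key step: step 10

Assumption: the configuration at selenium in 15 and 21 and any minor C1 epimer of 14 do not matter, because these centres are erased in the following step.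

Step 1
Reactants: 1 diethyl ketomalonate; 2 tert-butyl (triphenylphosphoranylidene)acetate
Product: 3 2-tert-butyl 1,1-diethyl ethene-1,1,2-tricarboxylate
Conditions: CH2Cl2, 0 °C → rt
Reagents that add atoms: none
Why: Wittig olefination of the very electrophilic central ketone with a stabilised ylide should give the triester alkene, which has no E/Z isomers and carries one ester (t-Bu) that later survives borohydride.

Step 2
Reactants: 4 (R)-citronellal; 3 triester acceptor
Product: 5 2-tert-butyl 1,1-diethyl (2S,3S,4R)-3-formyl-4,8-dimethylnon-7-ene-1,1,2-tricarboxylate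
Conditions: (R)-2-[diphenyl(trimethylsilyloxy)methyl]pyrrolidine (10 mol %), 4-nitrophenol (10 mol %), toluene, 0 °C
Reagents that add atoms: none
Why: In this diarylprolinol silyl ether (enamine) catalysed Michael addition of an aldehyde to an alkylidene-malonate-type acceptor, only attack at the CH(CO2t-Bu) carbon gives a malonate anion; the (R)-catalyst shields one enamine face and should set C8 as S, the usual acyclic synclinal approach should place C7 syn to it (S), and C1′ comes in unchanged from 4.

Step 3
Reactants: 5 Michael adduct
Product: 6 2-tert-butyl 1,1-diethyl (2S,3S,4R)-3-ethenyl-4,8-dimethylnon-7-ene-1,1,2-tricarboxylate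
Conditions: Zn, CH2Br2, TiCl4, THF–CH2Cl2, 0 °C → rt
Reagents that add atoms: dibromomethane BrCBr
Why: Takai–Lombardo methylenation uses a non-basic gem-dimetallic reagent that takes aldehydes but not esters, so C8 (α to the aldehyde) should not epimerise and retro-Michael cleavage is avoided; no new stereocentre forms.

Step 4
Reactants: 6 diene triester
Product: 7 tert-butyl (2S,3S,4R)-2-(1,3-dihydroxypropan-2-yl)-3-ethenyl-4,8-dimethylnon-7-enoate
Conditions: LiBH4, THF, 0 °C → rt; H2O
Reagents that add atoms: none
Why: Borohydride ester reduction should take both ethyl esters to the 2-substituted propane-1,3-diol and spare the hindered tert-butyl ester and the alkenes; C6 is still prochiral.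

Step 5
Reactants: 7 diol ester
Product: 8 (3S,4R)-3-[(3S,4R)-4,8-dimethylnona-1,7-dien-3-yl]-4-(hydroxymethyl)oxolan-2-one (trans)
Conditions: KOt-Bu (10 mol %), THF, 0 °C → rt; AcOH quench
Reagents that add atoms: none
Why: In this alkoxide-catalysed lactonisation (5-exo-trig transesterification) acyl transfer between the two diastereotopic CH2OH arms is reversible, so C6 should settle thermodynamically as the trans-3,4-disubstituted lactone, while catalytic alkoxide is too weak to enolise C7.

Step 6
Reactants: 8 hydroxymethyl lactone
Product: 9 (3S,4S)-4-[(3S,4R)-4,8-dimethylnona-1,7-dien-3-yl]-5-oxooxolane-3-carbaldehyde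
Conditions: Dess–Martin periodinane, CH2Cl2, 0 °C → rt
Reagents that add atoms: none
Why: Dess–Martin oxidation is neutral and stops at the aldehyde, which avoids β-elimination of the acyloxy group; the epimerisable C6 stays in its more stable trans arrangement.

Step 7
Reactants: 10 propyne; 9 lactone aldehyde
Product: 13 (3S,4S)-3-[(3S,4R)-4,8-dimethylnona-1,7-dien-3-yl]-4-[(1R,2E)-1-hydroxybut-2-enyl]oxolan-2-one, via chloro(propenyl)zirconocene 11 (not isolated), via methyl(propenyl)zinc 12 (not isolated)
Conditions: 10, Cp2Zr(H)Cl, CH2Cl2, rt; Me2Zn, −65 °C; then 9, −65 → 0 °C; H2O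
Reagents that add atoms: none
Why: Hydrozirconation of the alkyne (syn addition, hence E), Zr→Zn transmetalation and 1,2-addition of the alkenylzinc to the aldehyde are tolerated by lactones; Felkin–Anh attack anti to the C6–C7 bond should set the C5 carbinol as R.

Step 8
Reactants: 13 allylic alcohol
Product: 14 (3aS,4R,6S,7S,7aS)-7-[(2R)-6-methylhept-5-en-2-yl]-6-[(phenylselanyl)methyl]-4-[(E)-prop-1-enyl]hexahydro-1H-furo[3,4-c]pyran-1-one (trans-fused; propenyl axial)
Conditions: N-(phenylseleno)phthalimide, CSA (10 mol %), CH2Cl2, −78 → 0 °C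
Reagents that add atoms: N-(phenylseleno)phthalimide O=C1c2ccccc2C(=O)N1[Se]c1ccccc1
Why: In this phenylselenoetherification the C5 hydroxyl opens the seleniranium ion of the terminal vinyl group 6-exo (Markovnikov), and reversible selenium transfer leaves the alkenes without a nearby hydroxyl untouched; a chair transition state should place CH2SePh equatorial at C1, a centre erased in step 10.

Step 9
Reactants: 14 selenide
Product: 15 selenoxide of 14 (mixture at Se)
Conditions: m-CPBA (1.0 equiv), CH2Cl2, −78 °C; cold aq NaHCO3 wash
Reagents that add atoms: m-chloroperbenzoic acid O=C(OO)c1cccc(Cl)c1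
Why: Selenide oxidation is far faster than epoxidation at −78 °C, and the selenoxide can be handled because its only β-hydrogen sits on the oxygen-bearing C1, toward which syn elimination is slow; no carbon stereocentre changes.

Step 10
Reactants: 15 selenoxide
Product: 17 (3aS,4Z,6R,9S,9aR)-6-methyl-9-[(2R)-6-methylhept-5-en-2-yl]-3,3a,6,7,9,9a-hexahydrocycloocta[c]furan-1,8-dione, via 2-methylenetetrahydropyran 16 (not isolated)
Conditions: i-Pr2NEt, mesitylene, base-washed sealed tube, 110 °C then 190 °C
Reagents that add atoms: none
Why: On heating, 15 should lose PhSeOH by syn elimination through its only β-hydrogen (H–C1) to give 16, whose C2=C1–O–C5–C4=C3 array is an allyl vinyl ether that undergoes a Claisen [3,3] shift, forming C2–C3 and breaking C5–O. The closest known reaction type is the Claisen ring expansion of 2-methylene-6-vinyltetrahydropyrans to 4-cyclooctenones, including its selenoxide-triggered form. The eight-membered ring closes by two-carbon enlargement of the pyran through a chair-like six-centre array bridged by C8–C7–C6 (a bicyclo[3.3.1]-type transition state), and this bridge, axial at C5, forces the new C4=C5 bond to be Z. The only new stereocentre, C3 (R), arises by suprafacial chirality transfer from C5: the (E)-propenyl group is axial and cis to the C8 side chain, its methyl is equatorial (exo) in the chair array, and C2 can reach only one alkene face. The step needs the exocyclic enol ether to rearrange faster than it isomerises to the C1=C8 enol ether (which would also erase C8), and it needs the chair to beat the boat (which would give the C3 epimer). Acid-free conditions (amine, base-washed glass) secure the first, and the trans-fused lactone secures the second by locking the pyran chair with propenyl axial and all other groups equatorial.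

Step 11
Reactants: 17 cyclooctenone
Product: 18 (3aS,4Z,6R,8R,9S,9aR)-8-hydroxy-6-methyl-9-[(2R)-6-methylhept-5-en-2-yl]-3a,6,7,8,9,9a-hexahydrocycloocta[c]furan-1(3H)-one
Conditions: L-Selectride, THF, −78 °C; H2O
Reagents that add atoms: none
Why: In this sterically controlled ketone reduction, chemoselective over the lactone at −78 °C, the bulky hydride should attack C1=O from the ring face opposite the adjacent C8 side chain and place the hydroxyl cis to it (C1 R).

Step 12
Reactants: 18 cyclooctenol
Product: 19 cyclopropane alcohol (target numbering 1R,3R,4S,5S,6S,7R,8S,1′R; CH2 syn to the C1 hydroxyl and anti to the C3 methyl; saturated trans-lactone)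
Conditions: Et2Zn, CH2I2, CH2Cl2, −20 → 0 °C; H2O
Reagents that add atoms: diiodomethane ICI
Why: In this hydroxyl-directed Simmons–Smith cyclopropanation (Furukawa variant) the C1 zinc alkoxide should deliver CH2 across the ring to the nearby Z-alkene faster than the remote trisubstituted alkene reacts, on the face syn to oxygen and anti to the C3 methyl, which sets C4 and C5 (S,S).

Step 13
Reactants: 19 cyclopropane alcohol
Product: 20 α-(phenylselanyl) lactone (C7 R; Se cis to H–C6; now cis-fused)
Conditions: LDA (2.5 equiv), THF, −78 °C; PhSeCl; AcOH, −78 °C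
Reagents that add atoms: benzeneselenenyl chloride Cl[Se]c1ccccc1
Why: In this α-selenenylation of the lactone enolate (the hydroxyl is carried as its lithium alkoxide) PhSe+ should add to the convex enolate face that carries H–C6, because the eight-membered ring covers the other face; the cold acid quench prevents acyl transfer to the C1 alkoxide.

Step 14
Reactants: 20 α-selenide
Product: 22 deacetyl target (C1 alcohol with the C6=C7 butenolide), via lactone selenoxide 21 (not isolated)
Conditions: m-CPBA (1.0 equiv), CH2Cl2, −78 °C; i-Pr2NEt, → rt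
Reagents that add atoms: none
Why: Selenoxide syn elimination should use the cis H–C6 within the lactone ring to give the conjugated endocyclic butenolide, erasing the relay centres C6 and C7 and leaving C8 untouched.

Step 15
Reactants: 22 alcohol
Product: 23 CNP0018922.1 (target numbering 1R,3R,4S,5S,8S,1′R)
Conditions: Ac2O, DMAP (cat.), pyridine, CH2Cl2, rt
Reagents that add atoms: acetic anhydride CC(=O)OC(C)=O
Why: DMAP-catalysed acetylation of the secondary alcohol proceeds with retention at C1 and is harmless to the butenolide, cyclopropane and alkene.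

Compound list
1 | diethyl ketomalonate | CCOC(=O)C(=O)C(=O)OCC | starting material
2 | tert-butyl (triphenylphosphoranylidene)acetate | CC(C)(C)OC(=O)C=P(c1ccccc1)(c1ccccc1)c1ccccc1 | starting material
3 | 2-tert-butyl 1,1-diethyl ethene-1,1,2-tricarboxylate | CCOC(=O)C(=CC(=O)OC(C)(C)C)C(=O)OCC | intermediate
4 | (R)-citronellal | O=CC[C@H](C)CCC=C(C)C | starting material
5 | Michael adduct aldehyde (2S,3S,4R) | O=C[C@@H]([C@H](C)CCC=C(C)C)[C@H](C(=O)OC(C)(C)C)C(C(=O)OCC)C(=O)OCC | intermediate
6 | vinyl triester (2S,3S,4R) | C=C[C@@H]([C@H](C)CCC=C(C)C)[C@H](C(=O)OC(C)(C)C)C(C(=O)OCC)C(=O)OCC | intermediate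
7 | diol tert-butyl ester (2S,3S,4R) | C=C[C@@H]([C@H](C)CCC=C(C)C)[C@H](C(=O)OC(C)(C)C)C(CO)CO | intermediate
8 | trans hydroxymethyl lactone | C=C[C@@H]([C@H](C)CCC=C(C)C)[C@@H]1C(=O)OC[C@H]1CO | intermediate
9 | trans formyl lactone | C=C[C@@H]([C@H](C)CCC=C(C)C)[C@@H]1C(=O)OC[C@H]1C=O | intermediate
10 | propyne | CC#C | starting material
11 | chloro[(E)-prop-1-enyl]zirconocene | C/C=C/[Zr](Cl)(C1C=CC=C1)C1C=CC=C1 | intermediate
12 | methyl[(E)-prop-1-enyl]zinc | C/C=C/[Zn]C | intermediate
13 | (1R,2E)-allylic alcohol lactone | C=C[C@@H]([C@H](C)CCC=C(C)C)[C@@H]1C(=O)OC[C@H]1[C@H](O)/C=C/C | intermediate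
14 | phenylselanylmethyl pyran-lactone | c1ccccc1[Se]C[C@H]1O[C@H](/C=C/C)[C@@H]2COC(=O)[C@H]2[C@@H]1[C@H](C)CCC=C(C)C | intermediate
15 | selenoxide of 14 | O=[Se](c1ccccc1)C[C@H]1O[C@H](/C=C/C)[C@@H]2COC(=O)[C@H]2[C@@H]1[C@H](C)CCC=C(C)C | intermediate
16 | (3aS,4R,7S,7aR)-6-methylidene-7-[(2R)-6-methylhept-5-en-2-yl]-4-[(E)-prop-1-enyl]hexahydro-1H-furo[3,4-c]pyran-1-one | C=C1O[C@H](/C=C/C)[C@@H]2COC(=O)[C@H]2[C@@H]1[C@H](C)CCC=C(C)C | intermediate
17 | cyclooct-4-enone trans-lactone | O=C1C[C@@H](C)/C=C\[C@@H]2COC(=O)[C@H]2[C@@H]1[C@H](C)CCC=C(C)C | intermediate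
18 | cyclooct-4-enol trans-lactone | O[C@@H]1C[C@@H](C)/C=C\[C@@H]2COC(=O)[C@H]2[C@@H]1[C@H](C)CCC=C(C)C | intermediate
19 | cyclopropane alcohol | O[C@@H]1C[C@@H](C)[C@@H]2C[C@@H]2[C@@H]3COC(=O)[C@H]3[C@@H]1[C@H](C)CCC=C(C)C | intermediate
20 | α-(phenylselanyl) lactone | O[C@@H]1C[C@@H](C)[C@@H]2C[C@@H]2[C@@H]3COC(=O)[C@]3([Se]c4ccccc4)[C@@H]1[C@H](C)CCC=C(C)C | intermediate
21 | lactone selenoxide | O[C@@H]1C[C@@H](C)[C@@H]2C[C@@H]2[C@@H]3COC(=O)[C@]3([Se](=O)c4ccccc4)[C@@H]1[C@H](C)CCC=C(C)C | intermediate
22 | deacetyl target | O[C@@H]1C[C@@H](C)[C@@H]2C[C@@H]2C2=C(C(=O)OC2)[C@@H]1[C@H](C)CCC=C(C)C | intermediate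
23 | CNP0018922.1 | CC(=O)O[C@@H]1C[C@@H](C)[C@@H]2C[C@@H]2C2=C(C(=O)OC2)[C@@H]1[C@H](C)CCC=C(C)C | target

Total step count: 15. Longest linear sequence: 15 steps (1 → 23), or 14 from (R)-citronellal.

Steps most likely to fail

Step 14. The selenoxide may eliminate toward H–C8 instead of H–C6, which would erase the C8 stereocentre. The fallback sets out from 18 and comes back at 22. Compound 18 is selenenylated as in step 13 to the α-(phenylselanyl) cyclooctenyl lactone F1. Oxidation (m-CPBA, −78 °C → rt) now meets an allylic H–C6, so elimination toward C6 gains diene conjugation and should give the dienyl butenolide alcohol F2. A hydroxyl-directed Simmons–Smith reaction then takes the C4=C5 bond, the only alkene near the zinc alkoxide (the butenolide alkene is electron-poor), and gives 22.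

Step 10. The exocyclic enol ether may isomerise to the endocyclic one or add selenenic acid before it rearranges, and C8 may epimerise in the hot, selenium-laden medium. The fallback sets out from 13 and comes back at 17. Iodoetherification (I2, NaHCO3, MeCN, 0 °C) gives the iodomethyl pyran-lactone F3. E2 elimination with DBU (toluene, 90 °C) gives 16, which is now isolated by filtration through basic alumina. Thermolysis of this selenium-free material in a base-washed tube gives 17.

Step 2. The syn/anti selectivity at C7 may be too low, or it may erode by retro-Michael reaction; this would misdirect every later relay (C6, C5, C3). The fallback sets out from 4 and comes back at 7. It moves to the nitroalkene acceptor class, for which the syn-selective enamine addition is best established. Compound 4 and tert-butyl (E)-3-nitroacrylate with the same (R)-catalyst give the nitro aldehyde F4. Takai–Lombardo methylenation gives the nitro diene F5. A double Henry reaction with aqueous formaldehyde (cat. Et3N) gives the nitro diol F6. Radical denitration of the tertiary nitro group (Bu3SnH, AIBN, toluene, 80 °C) gives 7.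

Further compounds
F1 | step 14 | α-(phenylselanyl) cyclooctenyl lactone | O[C@@H]1C[C@@H](C)/C=C\[C@@H]2COC(=O)[C@]2([Se]c3ccccc3)[C@@H]1[C@H](C)CCC=C(C)C
F2 | step 14 | dienyl butenolide alcohol | O[C@@H]1C[C@@H](C)/C=C\C2=C(C(=O)OC2)[C@@H]1[C@H](C)CCC=C(C)C
F3 | step 10 | iodomethyl pyran-lactone | IC[C@H]1O[C@H](/C=C/C)[C@@H]2COC(=O)[C@H]2[C@@H]1[C@H](C)CCC=C(C)C
F4 | step 2 | tert-butyl (2S,3S,4R)-3-formyl-4,8-dimethyl-2-(nitromethyl)non-7-enoate | O=C[C@@H]([C@H](C)CCC=C(C)C)[C@H](C(=O)OC(C)(C)C)C[N+](=O)[O-]
F5 | step 2 | tert-butyl (2S,3S,4R)-3-ethenyl-4,8-dimethyl-2-(nitromethyl)non-7-enoate | C=C[C@@H]([C@H](C)CCC=C(C)C)[C@H](C(=O)OC(C)(C)C)C[N+](=O)[O-]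
F6 | step 2 | tert-butyl (2S,3S,4R)-2-(1,3-dihydroxy-2-nitropropan-2-yl)-3-ethenyl-4,8-dimethylnon-7-enoate | C=C[C@@H]([C@H](C)CCC=C(C)C)[C@H](C(=O)OC(C)(C)C)C(CO)(CO)[N+](=O)[O-]
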